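**Retrosynthetic overview**

1. Target 18 comes from the triol 15 by double angeloylation (O6, O10) and removal of the O2 silyl group; 15 already holds the complete cis-fused 5–7 skeleton.
2. Key disconnection: the seven-membered ring C1–C5–C6–C7–C8–C9–C10 is cut at C6–C7 and C9–C10 into the cis-cyclopentane-1,2-dicarbaldehyde 8 (C6 and C10 as CHO) and the chiral α-bromoallylboronate 13 (C7–C8(CH3)=C9). Forward, this is a one-pot [4+3] annulation: allylboration at C6, then Ni/Cr closure of C9–C10.
3. Enabling feature: in the seven-membered ring, O6–C6–C7–C8(CH3)=C9–C10–O10 is a (Z)-2-ene-1,5-diol that bridges the cis C1–C5 fusion bond. It is the retron of a 1,4-dialdehyde plus a 2-methylallyl 1,3-dianion, and both oxygens are pseudo-equatorial on the chair cycloheptene.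
4. Dialdehyde 8 comes from cyclobutene 7 by ozonolysis. The temporary cyclobutene (future C6 and C10) is built by [2+2] photocycloaddition of enone 3 with 1,2-dichloroethene anti to O2 (sets C1 and C5), exo addition of i-Pr at C4, and dechlorination. Enone 3 comes from commercial silyloxyenone 1.
5. Ring order: cyclopentane (present in 1), then the temporary cyclobutane (opened again in step 6), then the seven-membered ring, last, in step 9.

Key step: step 9

Remark: daucane numbering is used (C1 = methyl-bearing fusion carbon, C2 = CHOH, C3 = CH2, C4 = C(OH)i-Pr, C5 = fusion CH, C6–C10 = the remaining ring carbons); α is the face of the C1 methyl group and of C5–H, β the opposite face.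

**Route**

Step 1
Reactants: 1 (R)-4-(tert-butyldimethylsilyloxy)cyclopent-2-en-1-one
Product: 2 (3R,4R)-4-(tert-butyldimethylsilyloxy)-3-methyl-1-(trimethylsilyloxy)cyclopent-1-ene (3,4-trans)
Conditions: MeMgBr, CuBr·SMe2 (cat.), TMSCl, THF, −78 °C
Reagents that add atoms: methylmagnesium bromide, C[Mg]Br; chlorotrimethylsilane, C[Si](C)(C)Cl
Why: Copper-catalysed conjugate addition with in situ silyl trapping should deliver the methyl group trans to the silyloxy group and give the regiodefined enol silane; the new methine centre is transient, since step 2 turns it into an sp2 carbon.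

Step 2
Reactants: 2 (3R,4R)-4-(tert-butyldimethylsilyloxy)-3-methyl-1-(trimethylsilyloxy)cyclopent-1-ene
Product: 3 (R)-4-(tert-butyldimethylsilyloxy)-3-methylcyclopent-2-en-1-one
Conditions: Pd(OAc)2 (10 mol %), O2 (1 atm), DMSO, 25 °C
Reagents that add atoms: none
Why: In this Saegusa–Ito oxidation (Pd/O2 variant) the regiodefined enol silane can only lose the hydrogen on the methyl-bearing carbon, so the β-methyl enone should form with the silyloxy stereocentre (future C2) untouched.

Step 3
Reactants: 3 (R)-4-(tert-butyldimethylsilyloxy)-3-methylcyclopent-2-en-1-one; 4 (E)-1,2-dichloroethene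
Product: 5 4-exo-(tert-butyldimethylsilyloxy)-6,7-dichloro-5-methylbicyclo[3.2.0]heptan-2-one (cis-fused, cyclobutane on the face opposite to OTBS, chloride epimers)
Conditions: hν (ca. 350 nm, Pyrex), 4 (excess), CH2Cl2, −20 °C
Reagents that add atoms: none
Why: The enone–alkene [2+2] photocycloaddition should give the cis-fused bicycle with the alkene adding anti to the silyloxy group, which sets the quaternary C1 and C5 together; the two CHCl carbons (future C6 and C10) stay as an inconsequential epimer mixture.

Step 4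
Reactants: 5 4-exo-(tert-butyldimethylsilyloxy)-6,7-dichloro-5-methylbicyclo[3.2.0]heptan-2-one
Product: 6 4-exo-(tert-butyldimethylsilyloxy)-6,7-dichloro-5-methyl-2-exo-(propan-2-yl)bicyclo[3.2.0]heptan-2-ol (OH endo, cis to the cyclobutane)
Conditions: i-PrMgCl, CeCl3, THF, −78 °C; aq. NH4Cl
Reagents that add atoms: isopropylmagnesium chloride, CC(C)[Mg]Cl
Why: The organocerium 1,2-addition suppresses enolisation and reduction, and i-Pr should enter from the convex (exo) face because the concave face is blocked by the chlorinated cyclobutane, which sets C4 with its OH cis to the C5–C6 bond.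

Step 5
Reactants: 6 4-exo-(tert-butyldimethylsilyloxy)-6,7-dichloro-5-methyl-2-exo-(propan-2-yl)bicyclo[3.2.0]heptan-2-ol
Product: 7 4-exo-(tert-butyldimethylsilyloxy)-5-methyl-2-exo-(propan-2-yl)bicyclo[3.2.0]hept-6-en-2-ol
Conditions: Na, NH3(l)/THF, −78 °C; NH4Cl
Reagents that add atoms: none
Why: Dissolving-metal reductive elimination of the vicinal dichloride should give the strained cyclobutene without touching the silyl ether or the unconjugated alkene; no stereocentre changes.

Step 6
Reactants: 7 4-exo-(tert-butyldimethylsilyloxy)-5-methyl-2-exo-(propan-2-yl)bicyclo[3.2.0]hept-6-en-2-ol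
Product: 8 5-(tert-butyldimethylsilyloxy)-3-hydroxy-1-methyl-3-(propan-2-yl)cyclopentane-1,2-dicarbaldehyde (both CHO groups and the 3-OH on the β face; 1-CH3, 2-H, 3-i-Pr and 5-OTBS on the α face)
Conditions: O3, CH2Cl2, −78 °C; PPh3, −78 → 0 °C; used crude
Reagents that add atoms: ozone, [O-][O+]=O
Why: Ozonolysis with reductive work-up should cleave only the strained cis-disubstituted cyclobutene and unveil C6 and C10 as two cis aldehydes under neutral conditions, so C5 is not epimerised.

Step 7
Reactants: 9 isopropenylmagnesium bromide; 10 (1R,2R)-1,2-dicyclohexylethane-1,2-diol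
Product: 12 (4R,5R)-4,5-dicyclohexyl-2-(prop-1-en-2-yl)-1,3,2-dioxaborolane, via diisopropyl isopropenylboronate 11 (not isolated)
Conditions: B(Oi-Pr)3, THF, −78 °C; HCl·Et2O; then 10, Et2O, MgSO4, 23 °C
Reagents that add atoms: triisopropyl borate, CC(C)OB(OC(C)C)OC(C)C
Why: Borylation of the Grignard reagent followed by transesterification with the chelating C2-symmetric diol is the standard entry to chiral boronic esters for the Matteson homologation; no stereocentre is formed.

Step 8
Reactants: 12 (4R,5R)-4,5-dicyclohexyl-2-(prop-1-en-2-yl)-1,3,2-dioxaborolane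
Product: 13 (4R,5R)-2-[(1S)-1-bromo-2-methylprop-2-en-1-yl]-4,5-dicyclohexyl-1,3,2-dioxaborolane
Conditions: CH2Br2, LDA, THF, −100 °C; ZnCl2, −100 → 23 °C; used at once
Reagents that add atoms: dibromomethane, BrCBr
Why: In this Matteson homologation LiCHBr2 forms the borate and the ZnCl2-promoted 1,2-migration of the alkenyl group displaces one bromide under control of the C2-symmetric diol, which should set the (S)-C–Br centre.

Step 9
Reactants: 8 5-(tert-butyldimethylsilyloxy)-3-hydroxy-1-methyl-3-(propan-2-yl)cyclopentane-1,2-dicarbaldehyde; 13 (4R,5R)-2-[(1S)-1-bromo-2-methylprop-2-en-1-yl]-4,5-dicyclohexyl-1,3,2-dioxaborolane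
Product: 15 2α-(tert-butyldimethylsilyloxy)-cis-dauc-8-ene-4β,6α,10β-triol, via bromoalkenyl borate aldehyde 14 (not isolated)
Conditions: 13 (1.05 equiv), CH2Cl2, 4 Å MS, −78 → 23 °C; then DMF–THF, CrCl2 (6 equiv), NiCl2 (2 mol %), 23 °C, 5 mM; aq. K/Na tartrate
Reagents that add atoms: none
Why: Proposed new method: a one-pot [4+3] annulation of a 1,4-dialdehyde with a 2-methylallyl 1,3-dianion equivalent, in which 13 first allylborates the C6 aldehyde through a Zimmerman–Traxler chair with the C–Br bond axial (A1,2 strain with the C8 methyl; closest known type: α-haloallylboronate addition giving (Z)-haloalkenes), and CrCl2/NiCl2 then turns the C9–Br bond of the borate 14 into an alkenylchromium(III) that adds to the C10 aldehyde (closest known type: intramolecular Nozaki–Hiyama–Kishi cyclisation). The seven-membered ring, the last ring of the skeleton, closes by C9–C10 bond formation as a 1,2-addition of the (Z)-alkenylchromium with retention of alkene geometry, so that C7 and C10 end cis on C8=C9. C6 is set by 1,3-chirality transfer from the (S)-C–Br centre of 13 in the chair, matched with attack anti to the C1 arm on the aldehyde held by the O4–H···O=C6 hydrogen bond. C10 is set in a chair-like cycloheptene transition state in which the C1 methyl, the C5–C4 bond, O6 and the chromium-bound O10 are all pseudo-equatorial, which is the 6α,10β arrangement of the target. The step needs chemoselectivity for the C6 over the C10 aldehyde in the boron stage, which the α-CH (not quaternary) position and the hydrogen bond from the cis O4–H should secure, and it needs O6 to stay boron-bound so that it cannot close onto C10 as a lactol, which is why no aqueous work-up separates the two stages.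

Step 10
Reactants: 15 2α-(tert-butyldimethylsilyloxy)-cis-dauc-8-ene-4β,6α,10β-triol; 16 angelic anhydride
Product: 17 6α,10β-bis(angeloyloxy)-2α-(tert-butyldimethylsilyloxy)-cis-dauc-8-en-4β-ol
Conditions: LiHMDS (2.2 equiv), THF, −78 °C; 16 (2.5 equiv), −78 → 0 °C; aq. NH4Cl
Reagents that add atoms: none
Why: O-Acylation of the two secondary lithium alkoxides with the anhydride (an alkoxide–anhydride esterification that keeps the Z geometry) should leave the hindered tertiary C4–OH free; no stereocentre changes.

Step 11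
Reactants: 17 6α,10β-bis(angeloyloxy)-2α-(tert-butyldimethylsilyloxy)-cis-dauc-8-en-4β-ol
Product: 18 6α,10β-bis(angeloyloxy)-cis-dauc-8-ene-2α,4β-diol (CNP0249167.1)
Conditions: HF·pyridine, pyridine/THF, 0 → 23 °C
Reagents that add atoms: none
Why: Buffered fluoride desilylation should cleave the secondary TBS ether without acyl migration or Z→E isomerisation of the angelates; no stereocentre changes.

**Compound list**

1 | (R)-4-(tert-butyldimethylsilyloxy)cyclopent-2-en-1-one | O=C1C=C[C@H](O[Si](C)(C)C(C)(C)C)C1 | starting material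
2 | (3R,4R)-4-(tert-butyldimethylsilyloxy)-3-methyl-1-(trimethylsilyloxy)cyclopent-1-ene | C[Si](C)(C)OC1=C[C@@H](C)[C@H](O[Si](C)(C)C(C)(C)C)C1 | intermediate
3 | (R)-4-(tert-butyldimethylsilyloxy)-3-methylcyclopent-2-en-1-one | O=C1C=C(C)[C@H](O[Si](C)(C)C(C)(C)C)C1 | intermediate
4 | (E)-1,2-dichloroethene | Cl/C=C/Cl | starting material
5 | 4-exo-(tert-butyldimethylsilyloxy)-6,7-dichloro-5-methylbicyclo[3.2.0]heptan-2-one (chloride epimers) | O=C1C[C@@H](O[Si](C)(C)C(C)(C)C)[C@]2(C)C(Cl)C(Cl)[C@H]12 | intermediate
6 | 4-exo-(tert-butyldimethylsilyloxy)-6,7-dichloro-5-methyl-2-exo-(propan-2-yl)bicyclo[3.2.0]heptan-2-ol | CC(C)[C@@]1(O)C[C@@H](O[Si](C)(C)C(C)(C)C)[C@]2(C)C(Cl)C(Cl)[C@H]12 | intermediate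
7 | 4-exo-(tert-butyldimethylsilyloxy)-5-methyl-2-exo-(propan-2-yl)bicyclo[3.2.0]hept-6-en-2-ol | CC(C)[C@@]1(O)C[C@@H](O[Si](C)(C)C(C)(C)C)[C@]2(C)C=C[C@H]12 | intermediate
8 | 5-(tert-butyldimethylsilyloxy)-3-hydroxy-1-methyl-3-(propan-2-yl)cyclopentane-1,2-dicarbaldehyde (CHO groups cis) | CC(C)[C@@]1(O)C[C@@H](O[Si](C)(C)C(C)(C)C)[C@](C)(C=O)[C@@H]1C=O | intermediate
9 | isopropenylmagnesium bromide | C=C(C)[Mg]Br | starting material
10 | (1R,2R)-1,2-dicyclohexylethane-1,2-diol | O[C@H](C1CCCCC1)[C@H](O)C1CCCCC1 | starting material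
11 | diisopropyl isopropenylboronate (not isolated) | C=C(C)B(OC(C)C)OC(C)C | intermediate
12 | (4R,5R)-4,5-dicyclohexyl-2-(prop-1-en-2-yl)-1,3,2-dioxaborolane | C=C(C)B1O[C@H](C2CCCCC2)[C@@H](C2CCCCC2)O1 | intermediate
13 | (4R,5R)-2-[(1S)-1-bromo-2-methylprop-2-en-1-yl]-4,5-dicyclohexyl-1,3,2-dioxaborolane | C=C(C)[C@@H](Br)B1O[C@H](C2CCCCC2)[C@@H](C2CCCCC2)O1 | intermediate
14 | bromoalkenyl borate aldehyde: adduct of 13 at C6 of 8, O6 boron-bound, (Z)-C8=C9–Br, C10 still CHO (not isolated) | CC(C)[C@@]1(O)C[C@@H](O[Si](C)(C)C(C)(C)C)[C@](C)(C=O)[C@@H]1[C@H](OB2O[C@H](C3CCCCC3)[C@@H](C3CCCCC3)O2)C/C(C)=C\Br | intermediate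
15 | 2α-(tert-butyldimethylsilyloxy)-cis-dauc-8-ene-4β,6α,10β-triol | O[C@@H]1CC(C)=C[C@@H](O)[C@@]2(C)[C@H](O[Si](C)(C)C(C)(C)C)C[C@](O)(C(C)C)[C@@H]12 | intermediate
16 | angelic anhydride, (Z)-2-methylbut-2-enoic anhydride | C/C=C(/C)C(=O)OC(=O)/C(C)=C\C | starting material
17 | 6α,10β-bis(angeloyloxy)-2α-(tert-butyldimethylsilyloxy)-cis-dauc-8-en-4β-ol | C/C=C(/C)C(=O)O[C@@H]1CC(C)=C[C@@H](OC(=O)/C(C)=C\C)[C@@]2(C)[C@H](O[Si](C)(C)C(C)(C)C)C[C@](O)(C(C)C)[C@@H]12 | intermediate
18 | 6α,10β-bis(angeloyloxy)-cis-dauc-8-ene-2α,4β-diol (CNP0249167.1) | C/C=C(/C)C(=O)O[C@@H]1CC(C)=C[C@@H](OC(=O)/C(C)=C\C)[C@@]2(C)[C@H](O)C[C@](O)(C(C)C)[C@@H]12 | target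

**Summary**

Total step count: 11
Longest linear sequence: 9 (steps 1–6, 9, 10, 11)

**Steps most likely to fail**

Step 9 (Proposed new method). The boron stage may lose chemoselectivity and add at the C10 aldehyde. The O6 borate may close onto the C10 aldehyde as a lactol-type acetal and withhold it from the chromium stage. The alkenylchromium may be protonated before it cyclises. The fallback sets out from 8 and 13 and comes back at 15. The allylboration is run alone and worked up with aqueous diethanolamine, so that O6 closes onto C10 and the bromo lactol F1 is isolated as an anomer mixture. Oxidation with TEMPO and PhI(OAc)2 gives the cis-fused γ-lactone, the bromo lactone F2. Treatment with t-BuLi at −100 °C effects Br/Li exchange, and the alkenyllithium acylates the lactone carbonyl (Parham cyclisation), which closes the seven-membered ring at the ketone level and gives the hydroxy enone F3 after work-up. Luche reduction (NaBH4, CeCl3, MeOH, −78 °C), with axial hydride delivery giving the pseudo-equatorial 10β-alcohol, returns to 15.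

Step 6. The β-hydroxy cis-dialdehyde may epimerise at C5, undergo retro-aldol cleavage of C4–C5, or be over-oxidised during ozonide reduction. The fallback sets out from 3 and comes back at 8. Photocycloaddition of 3 with 2,2-dimethyl-1,3-dioxole gives the acetonide photoadduct F4. Organocerium addition of i-Pr (as in step 4) gives the acetonide tertiary alcohol F5. Aqueous acetic acid removes the acetonide to give the cyclobutanediol F6. Glycol cleavage with NaIO4 at pH 7 then releases 8 without ozone.

Step 10. Acylation of the hindered 6α-OH may stay incomplete, and the angelate may isomerise to the tiglate under the basic conditions. The fallback sets out from 15 and comes back at 17. Both secondary alcohols are esterified (DCC, DMAP) with 2-[bis(2,2,2-trifluoroethoxy)phosphoryl]propanoic acid to give the bis(phosphonopropionate) F7. A double Still–Gennari olefination with acetaldehyde (KHMDS, 18-crown-6, THF, −78 °C) then builds both (Z)-2-methylbut-2-enoates on the ester and gives 17.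

Further compounds
F1 | step 9 | bromo lactol (C6–O–C10 hemiacetal, anomer mixture) | CC(C)[C@@]1(O)C[C@@H](O[Si](C)(C)C(C)(C)C)[C@]2(C)C(O)O[C@H](C/C(C)=C\Br)[C@H]12
F2 | step 9 | bromo lactone (C10 carbonyl, O6 ring oxygen) | CC(C)[C@@]1(O)C[C@@H](O[Si](C)(C)C(C)(C)C)[C@]2(C)C(=O)O[C@H](C/C(C)=C\Br)[C@H]12
F3 | step 9 | hydroxy enone (10-oxo analogue of 15) | O[C@@H]1CC(C)=CC(=O)[C@@]2(C)[C@H](O[Si](C)(C)C(C)(C)C)C[C@](O)(C(C)C)[C@@H]12
F4 | step 6 | acetonide photoadduct | O=C1C[C@@H](O[Si](C)(C)C(C)(C)C)[C@]2(C)C3OC(C)(C)OC3[C@H]12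
F5 | step 6 | acetonide tertiary alcohol | CC(C)[C@@]1(O)C[C@@H](O[Si](C)(C)C(C)(C)C)[C@]2(C)C3OC(C)(C)OC3[C@H]12
F6 | step 6 | cyclobutanediol | CC(C)[C@@]1(O)C[C@@H](O[Si](C)(C)C(C)(C)C)[C@]2(C)C(O)C(O)[C@H]12
F7 | step 10 | bis(phosphonopropionate) | CC(C(=O)O[C@@H]1CC(C)=C[C@@H](OC(=O)C(C)P(=O)(OCC(F)(F)F)OCC(F)(F)F)[C@@]2(C)[C@H](O[Si](C)(C)C(C)(C)C)C[C@](O)(C(C)C)[C@@H]12)P(=O)(OCC(F)(F)F)OCC(F)(F)F
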